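## The problem

Atoms are numbered as in the icetexane skeleton: ring A is C1–C5 and C10 (gem-dimethyl on C4), ring B is C5–C10 plus C20, and the quinone ring is C8, C9, C11–C14.

1. The target is a 2-methoxy-3-isopropyl-1,4-benzoquinone fused through C8=C9 to an 8-oxabicyclo[3.2.1]octene: one oxygen bridges C7 and C10, C5–C6 is the two-carbon bridge, C8=C9–C20 the three-carbon bridge, and ring A is fused at C5–C10.
2. There are three stereocentres (5R,7S,10S), but C7 is a hemiketal held by the bridge, so the task is the quaternary C10–O centre and its relation to C5.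
3. That relation is the demanding one: H-5 is syn to the oxygen bridge, so ring A lies on the endo face and the tetrahydrofuran ring O–C10–C5–C6–C7 is trans-fused to ring A. Adding a C20 nucleophile to a ring-A ketone anti to a C5 side chain would be expected to give the other C5 epimer.
4. The quinone carries four different substituents: OMe must sit beside the C11 carbonyl (C9/C20 side) and isopropyl beside the C14 carbonyl (C8/C7 side).
5. The hemiketal is a masked 10-hydroxy-7-ketone. Its β-oxygenated ketone precursors can eliminate or cleave by retro-aldol reaction, and while C5=C6 is present ring opening leads on to tropones. The quinone tolerates neither strong base nor organometallics and must come last.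
6. The enabling feature: O, C7, C6, C5 and C10 are the five ring atoms of a furan that shares its 2,3-bond with ring A (a 4,5,6,7-tetrahydrobenzofuran), and C20–C9–C8 is a three-carbon unit bonded to both furan α-carbons. H-5 syn to oxygen is what exo-face hydrogenation of the remaining furan double bond C5=C6 gives. The bridged core is therefore the (4+3) cycloadduct of a flat 2-methoxyfuran and an oxyallyl cation, and its C8–C9 edge can carry the quinone.

## Retrosynthesis

**22 ⇒ 20 (through 21).** Only C–O bonds and the oxidation level change: the quinone and hemiketal are unveiled together from hydroquinone methyl ketal 20. The quinone would not survive the organolithium steps, and the bridged methyl ketal hydrolyses most easily while the ring is still an electron-rich hydroquinone. The forward step needs dilute acid, then a mild oxidant.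

**20 ⇒ 18 ⇒ 17 + 16.** The quinone ring is cut at C8–C14 and C9–C11. Hydroquinone 20 is the thermal ring-expansion product (via ketene 19) of the 4-alkenyl-4-hydroxycyclobutenone 18, made from vinyllithium 17 and cyclobutenedione 16; 16 comes in two steps from dimethyl squarate 14 via 15. The neighbouring cuts (C10–C20 and C7–C8 to a preformed arene) need a pentasubstituted benzene built one substituent at a time. Here OMe and isopropyl arrive together, and their positions follow from which carbonyl of 16 is attacked. The halves are a C8 squarate piece and a tricyclic vinyl metal with no aromatic ring. The demand: the metal must be on C9 with the double bond to C8, not C20 (stannane 13).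

**13 ⇒ 12 ⇒ 10 ⇒ 8.** No skeletal bond is cut; the issue is which α-methylene of ketone 8 (C8 or C20) becomes sp2. Direct deprotonation cannot be trusted, and a C20 enolate could expel the bridging oxygen. The C7 ketal is used as the marker. Acid opens 8 to vinylogous ester 9, whose enol ether can only lie between C7 and C8. Bromonium-induced re-closure gives bromo ketone 10. Reductive enolate formation (11) and O-sulfonylation give triflate 12, then 13.

**8 ⇒ 7 ⇒ 4 + 5 (through 6).** C10–C20 and C7–C8 are cut together, and H2 is removed from C5–C6: a (4+3) cycloaddition of 2-methoxyfuran 4 with the oxyallyl cation 6 from trichloroacetone 5, then hydrogenation. Cutting only one bond (butenolide alkylation, then acylation) costs steps and loses the C7 methoxy marker. Precursor 4 is flat, achiral and C11; adduct 7 has ring B, the oxygen bridge and both bridgehead centres. The forward reaction must select one enantiotopic face of 4; cation 6 is symmetrical, so there is no regiochemical question. Hydrogenation must come from the exo face.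

**4 ⇒ 3 ⇒ 2 ⇒ 1.** Furan functional-group changes only: methanol elimination from the 2,5-dimethoxy-2,5-dihydrofuran 3, oxidative methoxylation of furan 2, and geminal dimethylation of commercial ketone 1.

## Roads not taken

**Alternative 1:** (the obvious one) Cut C10–C20 and C7–C8 to a preformed arene. A (2-bromo-4-isopropyl-3,5,6-trimethoxyphenyl)methyl metal reagent is added to a ring-A keto ester to give (3aR,7aS)-7a-[(2-bromo-3,5,6-trimethoxy-4-isopropylphenyl)methyl]-4,4-dimethylhexahydro-1-benzofuran-2(3H)-one (A1). Bromine–lithium exchange and Parham-type attack of the aryllithium on the lactone close ring B as the hemiketal; oxidative demethylation gives the quinone. The chosen plan is better for three reasons: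
- A1 must be the trans-fused lactone, but benzyl addition anti to the C5 side chain leads to the cis-fused one, so C5 would need a separate correction.
- The bromoarene needs several sequential metalation and halogenation steps.
- In the chosen route C5 follows from an intrinsic facial bias, and the quinone substituents come from squarate in two steps.

**Alternative 2:** Cut the same two ring-B bonds but use a diene instead of a furan. Cyclopropanation of 1-(tert-butyldimethylsilyloxy)-6,6-dimethyl-2-vinylcyclohexene by a siloxyvinyl diazoacetate, catalysed by Rh2(S-PTAD)4, is followed by divinylcyclopropane Cope rearrangement. This [3,3] shift carries the cyclopropane configuration to quaternary C10 and gives methyl (S)-cycloheptadiene carboxylate A2. Enantiocontrol is well precedented, but: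
- A2 carries an ester on C8 that must be removed before benzannulation, which reopens the C8/C20 question.
- C7 arrives as CH2 and needs a later oxidation.
- The C10 silyl ether is β to the unveiled C9 ketone with no bridge to hold it.

The furan route delivers C7 at the ketal level and the regiochemical marker in the same step, and is shorter by about four steps.

**Alternative 3:** Cut the two-carbon bridge (C10–C5 and C7–C6). Rh2(OAc)4 decomposes the aryl diazo ketone A3; the ester carbonyl ylide adds to the tethered alkyne and gives cycloadduct A4. This forms ring A, ring B and the bridge at once, with C5=C6 placed for exo hydrogenation. It fails on three counts: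
- It needs a hexasubstituted benzene with two different acyl groups at C8 and C9; both are flanked by OMe, so nothing places them relative to OMe and isopropyl.
- The α-alkyl diazo ketone invites 1,2-hydride shift.
- C20 enters as a ketone that must be removed.

The chosen plan never makes a substituted benzene by substitution chemistry.

Key step: step 4

Assumption: the target is taken as the ring-closed hemiketal written in the SMILES; the 10-hydroxy-7-ketone freed in the last step is assumed to close to it spontaneously, since only C7 is within reach of the C10 hydroxyl.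

Remark on names: tricyclic intermediates are named as 4a,8-epoxybenzo[7]annulenes; annulene C4a, C5, C6, C7, C8, C9, C9a correspond to icetexane C10, C20, C9, C8, C7, C6, C5.

## Route

Step 1
Reactants: 1 6,7-dihydro-1-benzofuran-4(5H)-one
Product: 2 4,4-dimethyl-4,5,6,7-tetrahydro-1-benzofuran
Conditions: Me2TiCl2 (from Me2Zn and TiCl4), CH2Cl2, −30 °C to 0 °C
Reagents that add atoms: dimethyltitanium dichloride, C[Ti](C)(Cl)Cl (made in the flask from dimethylzinc, C[Zn]C, and TiCl4)
Why: Geminal dimethylation of a ketone with Me2TiCl2: methyl addition, ionization to a cation stabilised by the furan ring, and a second methyl transfer at the same carbon, which restores the furan; no stereocentre is formed.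

Step 2
Reactants: 2 4,4-dimethyl-4,5,6,7-tetrahydro-1-benzofuran
Product: 3 2,7a-dimethoxy-4,4-dimethyl-2,4,5,6,7,7a-hexahydro-1-benzofuran
Conditions: Br2, MeOH, Na2CO3, −40 °C
Reagents that add atoms: methanol, CO
Why: Clauson-Kaas-type oxidative 1,4-dimethoxylation across the two furan α-carbons; the diastereomer mixture does not matter because both centres become sp2 again in step 3.

Step 3
Reactants: 3 2,7a-dimethoxy-4,4-dimethyl-2,4,5,6,7,7a-hexahydro-1-benzofuran
Product: 4 2-methoxy-4,4-dimethyl-4,5,6,7-tetrahydro-1-benzofuran
Conditions: TMSOTf, i-Pr2NEt, CH2Cl2, −20 °C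
Reagents that add atoms: none
Why: Acetal-to-enol-ether elimination: the silyl triflate ionizes the tertiary C7a ketal methoxy group and the amine removes H-2, the only hydrogen whose loss aromatizes the ring, so the remaining methoxy group sits on the future C7.

Step 4
Reactants: 4 2-methoxy-4,4-dimethyl-4,5,6,7-tetrahydro-1-benzofuran; 5 1,1,3-trichloropropan-2-one
Product: 7 (4aR,8S)-5,7-dichloro-8-methoxy-1,1-dimethyl-1,2,3,4,7,8-hexahydro-4a,8-epoxybenzo[7]annulen-6(5H)-one, via oxyallyl cation 6 (not isolated)
Conditions: 1,1′-(trans-cyclohexane-1,2-diyl)bis{3-[3,5-bis(trifluoromethyl)phenyl]thiourea} (10 mol %), Na2CO3, 4 Å molecular sieves, PhMe, −30 °C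
Reagents that add atoms: none
Why: Proposed new method: enolization of 5 and loss of chloride give the 1,3-dichloro-2-oxidoallyl cation 6, held at oxygen as a hydrogen-bonded ion pair by the chiral bis-thiourea (which takes the role the fluorinated alcohol plays in the classical base-induced generation of oxyallyl cations from α-halo ketones), and 6 adds across the two α-carbons of furan 4 in a (4+3) cycloaddition; the closest known reaction types are the racemic (4+3) cycloaddition of furans with oxyallyl cations from polyhalo ketones and the enantioselective capture of hydrogen-bond-donor-bound oxyallyl and siloxyallyl cations by π-nucleophiles, furans included. The addition should be asynchronous: C7a of 4 (future C10, the position para-like to OMe) bonds first, and the 2-methoxyfuranium ion is then closed at C2 (future C7) by the chloro-enolate carbon. This single event closes the seven-membered ring B and with it the oxygen-bridged six-membered ring, both by two-bond suprafacial (4+3) closure on one face of the planar furan, so C10 and C7 are necessarily formed cis to the oxygen bridge. Their absolute configuration depends on which enantiotopic face of 4 is attacked, which the chiral ion pair must control (the catalyst antipode that gives the 10S series is used); the two CHCl centres are of no consequence because both chlorines leave in step 5. No regiochemical question arises because 6 is symmetrical, plain furan alkylation is blocked because neither α-carbon can rearomatize by proton loss, and the gem-dimethyl group shields the only free ring position. Adduct 7 is kept away from acid, since ring opening and loss of water would lead to a tropone.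

Step 5
Reactants: 7 (4aR,8S)-5,7-dichloro-8-methoxy-1,1-dimethyl-1,2,3,4,7,8-hexahydro-4a,8-epoxybenzo[7]annulen-6(5H)-one
Product: 8 (4aS,8S,9aR)-8-methoxy-1,1-dimethyldecahydro-4a,8-epoxybenzo[7]annulen-6-one
Conditions: H2 (3 atm), Pd/C, Et3N, EtOAc, 23 °C
Reagents that add atoms: none
Why: Catalytic hydrogenation with hydrogenolysis of both α-chloro ketone C–Cl bonds; hydrogen reaches C5=C6 from the exo face (the side of the oxygen bridge, the other being covered by the three-carbon bridge), which sets C5 with H-5 syn to oxygen and ring A endo, as in the target.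

Step 6
Reactants: 8 (4aS,8S,9aR)-8-methoxy-1,1-dimethyldecahydro-4a,8-epoxybenzo[7]annulen-6-one
Product: 10 (4aS,8S,9aR)-7-bromo-8-methoxy-1,1-dimethyldecahydro-4a,8-epoxybenzo[7]annulen-6-one, via vinylogous ester 9 (not isolated)
Conditions: camphorsulfonic acid (5 mol %), CH2Cl2, 23 °C; then NaHCO3, NBS, 0 °C
Reagents that add atoms: N-bromosuccinimide, O=C1CCC(=O)N1Br
Why: Acid-catalysed opening of the bridged β-alkoxy ketone gives the conjugated vinylogous ester 9, whose enol ether can only lie between C7 and C8 because only the C7–O bond can ionize; bromination of its nucleophilic α-carbon and 5-exo capture of the methoxy-oxocarbenium ion by the C10 hydroxyl (bromoetherification) rebuild the bridged ketal with bromine on C8 alone. C5 and C10 are untouched, and the C8 epimer mixture is lost in step 7.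

Step 7
Reactants: 10 (4aS,8S,9aR)-7-bromo-8-methoxy-1,1-dimethyldecahydro-4a,8-epoxybenzo[7]annulen-6-one
Product: 12 (4aS,8S,9aR)-8-methoxy-1,1-dimethyl-1,2,3,4,5,8,9,9a-octahydro-4a,8-epoxybenzo[7]annulen-6-yl trifluoromethanesulfonate, via lithium enolate 11 (not isolated)
Conditions: Me2CuLi, THF, −78 °C; then N-(5-chloropyridin-2-yl)triflimide, −78 °C to −20 °C
Reagents that add atoms: N-(5-chloropyridin-2-yl)-1,1,1-trifluoro-N-(trifluoromethylsulfonyl)methanesulfonamide, FC(F)(F)S(=O)(=O)N(c1ccc(Cl)cn1)S(=O)(=O)C(F)(F)F
Why: Reductive enolate formation from an α-bromo ketone with a cuprate places the enolate double bond between the carbonyl carbon and the former C–Br carbon only; O-sulfonylation with the reactive pyridyl triflimide at low temperature should trap it before it can open the bridged ketal by β-elimination.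

Step 8
Reactants: 12 (4aS,8S,9aR)-8-methoxy-1,1-dimethyl-1,2,3,4,5,8,9,9a-octahydro-4a,8-epoxybenzo[7]annulen-6-yl trifluoromethanesulfonate
Product: 13 trimethyl[(4aS,8S,9aR)-8-methoxy-1,1-dimethyl-1,2,3,4,5,8,9,9a-octahydro-4a,8-epoxybenzo[7]annulen-6-yl]stannane
Conditions: Me3SnSnMe3, Pd(PPh3)4 (5 mol %), LiCl, THF, 65 °C
Reagents that add atoms: hexamethyldistannane, C[Sn](C)(C)[Sn](C)(C)C
Why: Palladium-catalysed stannylation of an enol triflate with a distannane (Stille-type coupling); the double bond stays where the triflate fixed it.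

Step 9
Reactants: 14 3,4-dimethoxycyclobut-3-ene-1,2-dione (dimethyl squarate)
Product: 15 4-hydroxy-2,3-dimethoxy-4-(propan-2-yl)cyclobut-2-en-1-one
Conditions: i-PrMgCl, THF, −78 °C; then H2O
Reagents that add atoms: isopropylmagnesium chloride, CC(C)[Mg]Cl
Why: 1,2-Addition of a Grignard reagent to one of the two equivalent carbonyl groups of the squarate ester.

Step 10
Reactants: 15 4-hydroxy-2,3-dimethoxy-4-(propan-2-yl)cyclobut-2-en-1-one
Product: 16 3-methoxy-4-(propan-2-yl)cyclobut-3-ene-1,2-dione
Conditions: (CF3CO)2O, CH2Cl2, −78 °C to 0 °C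
Reagents that add atoms: none
Why: Standard squarate-to-cyclobutenedione conversion: trifluoroacetylation of the tertiary alcohol, ionization to the methoxy-stabilised cyclobutenyl cation, and loss of one O-methyl group.

Step 11
Reactants: 13 trimethyl[(4aS,8S,9aR)-8-methoxy-1,1-dimethyl-1,2,3,4,5,8,9,9a-octahydro-4a,8-epoxybenzo[7]annulen-6-yl]stannane; 16 3-methoxy-4-(propan-2-yl)cyclobut-3-ene-1,2-dione
Product: 18 4-hydroxy-3-methoxy-2-(propan-2-yl)-4-[(4aS,8S,9aR)-8-methoxy-1,1-dimethyl-1,2,3,4,5,8,9,9a-octahydro-4a,8-epoxybenzo[7]annulen-6-yl]cyclobut-2-en-1-one, via vinyllithium 17 (not isolated)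
Conditions: MeLi, THF, −78 °C; then 16, −78 °C; then H2O
Reagents that add atoms: none
Why: Tin–lithium exchange, then 1,2-addition of the vinyllithium to the more electrophilic carbonyl of 16, the one beside the methoxy-bearing carbon (the other is deactivated as a vinylogous ester). This choice places OMe next to the future C11 carbonyl and isopropyl next to C14; the carbinol centre forms as a mixture and is lost in step 12.

Step 12
Reactants: 18 4-hydroxy-3-methoxy-2-(propan-2-yl)-4-[(4aS,8S,9aR)-8-methoxy-1,1-dimethyl-1,2,3,4,5,8,9,9a-octahydro-4a,8-epoxybenzo[7]annulen-6-yl]cyclobut-2-en-1-one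
Product: 20 (5R,7S,10S)-7,10-epoxy-7,12-dimethoxyicetexa-8,11,13-triene-11,14-diol, via dienylketene 19 (not isolated)
Conditions: PhMe (degassed), 110 °C
Reagents that add atoms: none
Why: Squarate (cyclobutenone) benzannulation: thermal 4π ring opening to the dienylketene, 6π electrocyclization of the ketene carbon onto C8, and tautomerization to the hydroquinone. The aromatic ring is closed between the two halves with the substituent pattern fixed in step 11; no stereocentre of the core is involved.

Step 13
Reactants: 20 (5R,7S,10S)-7,10-epoxy-7,12-dimethoxyicetexa-8,11,13-triene-11,14-diol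
Product: 22 (5R,7S,10S)-7,10-epoxy-7-hydroxy-12-methoxyicetexa-8,12-diene-11,14-dione (target), via hydroquinone hemiketal 21 (not isolated)
Conditions: HCl (0.5 M aq.), THF, 23 °C; then FeCl3 (aq.)
Reagents that add atoms: water, O
Why: Acid hydrolysis of the bridged methyl ketal is easy at the hydroquinone stage, because the ring-opened benzylic oxocarbenium ion is stabilised by the ortho and para oxygens; the freed 10-hydroxy-7-ketone re-closes to the hemiketal. Mild oxidation of the hydroquinone then gives the methoxyquinone; C5, C7 and C10 are not touched.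

## Compound list

1 | 6,7-dihydro-1-benzofuran-4(5H)-one | O=C1CCCc2occc12 | starting material
2 | 4,4-dimethyl-4,5,6,7-tetrahydro-1-benzofuran | CC1(C)CCCc2occc12 | intermediate
3 | 2,7a-dimethoxy-4,4-dimethyl-2,4,5,6,7,7a-hexahydro-1-benzofuran (diastereomer mixture) | COC1C=C2C(C)(C)CCCC2(OC)O1 | intermediate
4 | 2-methoxy-4,4-dimethyl-4,5,6,7-tetrahydro-1-benzofuran | COc1cc2c(o1)CCCC2(C)C | intermediate
5 | 1,1,3-trichloropropan-2-one | ClCC(=O)C(Cl)Cl | starting material
6 | 1,3-dichloro-2-oxidoallyl cation | [O-]C(=CCl)[CH+]Cl | intermediate (not isolated)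
7 | (4aR,8S)-5,7-dichloro-8-methoxy-1,1-dimethyl-1,2,3,4,7,8-hexahydro-4a,8-epoxybenzo[7]annulen-6(5H)-one (CHCl centres as formed) | O=C1C(Cl)[C@]2(OC)C=C3C(C)(C)CCC[C@@]3(C1Cl)O2 | intermediate
8 | (4aS,8S,9aR)-8-methoxy-1,1-dimethyldecahydro-4a,8-epoxybenzo[7]annulen-6-one (H-9a syn to the oxygen bridge) | O=C1C[C@]2(OC)C[C@@H]3C(C)(C)CCC[C@@]3(C1)O2 | intermediate
9 | (4aS,9aR)-4a-hydroxy-8-methoxy-1,1-dimethyl-1,2,3,4,4a,5,9,9a-octahydro-6H-benzo[7]annulen-6-one | O=C1C=C(OC)C[C@@H]2C(C)(C)CCC[C@]2(O)C1 | intermediate (not isolated)
10 | (4aS,8S,9aR)-7-bromo-8-methoxy-1,1-dimethyldecahydro-4a,8-epoxybenzo[7]annulen-6-one (both C7 epimers) | O=C1C(Br)[C@]2(OC)C[C@@H]3C(C)(C)CCC[C@@]3(C1)O2 | intermediate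
11 | lithium (4aS,8S,9aR)-8-methoxy-1,1-dimethyl-1,2,3,4,5,8,9,9a-octahydro-4a,8-epoxybenzo[7]annulen-6-olate | [Li+].[O-]C1=C[C@]2(OC)C[C@@H]3C(C)(C)CCC[C@@]3(C1)O2 | intermediate (not isolated)
12 | (4aS,8S,9aR)-8-methoxy-1,1-dimethyl-1,2,3,4,5,8,9,9a-octahydro-4a,8-epoxybenzo[7]annulen-6-yl trifluoromethanesulfonate | O=S(=O)(OC1=C[C@]2(OC)C[C@@H]3C(C)(C)CCC[C@@]3(C1)O2)C(F)(F)F | intermediate
13 | trimethyl[(4aS,8S,9aR)-8-methoxy-1,1-dimethyl-1,2,3,4,5,8,9,9a-octahydro-4a,8-epoxybenzo[7]annulen-6-yl]stannane | C[Sn](C)(C)C1=C[C@]2(OC)C[C@@H]3C(C)(C)CCC[C@@]3(C1)O2 | intermediate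
14 | 3,4-dimethoxycyclobut-3-ene-1,2-dione (dimethyl squarate) | COC1=C(OC)C(=O)C1=O | starting material
15 | 4-hydroxy-2,3-dimethoxy-4-(propan-2-yl)cyclobut-2-en-1-one | COC1=C(OC)C(O)(C(C)C)C1=O | intermediate
16 | 3-methoxy-4-(propan-2-yl)cyclobut-3-ene-1,2-dione | COC1=C(C(C)C)C(=O)C1=O | intermediate
17 | [(4aS,8S,9aR)-8-methoxy-1,1-dimethyl-1,2,3,4,5,8,9,9a-octahydro-4a,8-epoxybenzo[7]annulen-6-yl]lithium | [Li]C1=C[C@]2(OC)C[C@@H]3C(C)(C)CCC[C@@]3(C1)O2 | intermediate (not isolated)
18 | 4-hydroxy-3-methoxy-2-(propan-2-yl)-4-[(4aS,8S,9aR)-8-methoxy-1,1-dimethyl-1,2,3,4,5,8,9,9a-octahydro-4a,8-epoxybenzo[7]annulen-6-yl]cyclobut-2-en-1-one (both carbinol epimers) | COC1=C(C(C)C)C(=O)C1(O)C4=C[C@]2(OC)C[C@@H]3C(C)(C)CCC[C@@]3(C4)O2 | intermediate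
19 | dienylketene from ring opening of 18 | O=C=C(C(C)C)C(OC)=C(O)C4=C[C@]2(OC)C[C@@H]3C(C)(C)CCC[C@@]3(C4)O2 | intermediate (not isolated)
20 | (5R,7S,10S)-7,10-epoxy-7,12-dimethoxyicetexa-8,11,13-triene-11,14-diol | COc1c(C(C)C)c(O)c2c(c1O)C[C@@]34CCCC(C)(C)[C@H]3C[C@]2(OC)O4 | intermediate
21 | (5R,7S,10S)-7,10-epoxy-12-methoxyicetexa-8,11,13-triene-7,11,14-triol | COc1c(C(C)C)c(O)c2c(c1O)C[C@@]34CCCC(C)(C)[C@H]3C[C@]2(O)O4 | intermediate (not isolated)
22 | (5R,7S,10S)-7,10-epoxy-7-hydroxy-12-methoxyicetexa-8,12-diene-11,14-dione | COC1=C(C(C)C)C(=O)C2=C(C[C@@]34CCCC(C)(C)[C@H]3C[C@]2(O)O4)C1=O | target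

## Step count and least certain steps

Total step count: 13. Longest linear sequence: 11 steps (steps 1–8 and 11–13); steps 9 and 10 make the squarate partner 16.

**Step 4 (key step, labelled as a proposed new method).** Most likely failures:
- weak discrimination of the two furan faces by the hydrogen-bonded oxyallyl ion pair;
- an uncatalysed background reaction;
- a stepwise path that ends in loss of the O-methyl group from the methoxyfuranium ion instead of ring closure.

Fallback with known chemistry, from 4 back to 8: auxiliary-controlled (4+3) cycloaddition of 4 with the α-alkoxy 2-(triethylsilyloxy)allyl cation that carries a 1-phenylethoxy group. The cation is generated with TMSOTf at −95 °C from 1-methoxy-1-(1-phenylethoxy)-2-(triethylsilyloxy)prop-2-ene. Its oxocarbenium carbon should bond to the nucleophilic C7a of 4 and give (4aR,8R)-8-methoxy-1,1-dimethyl-5-(1-phenylethoxy)-1,2,3,4,7,8-hexahydro-4a,8-epoxybenzo[7]annulen-6(5H)-one F1 (the auxiliary antipode is chosen for the 10S series). SmI2 in THF–MeOH removes the α-alkoxy group to give (4aS,8R)-8-methoxy-1,1-dimethyl-1,2,3,4,7,8-hexahydro-4a,8-epoxybenzo[7]annulen-6(5H)-one F2. Hydrogenation under the conditions of step 5 gives 8.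

**Step 6.** Most likely failures:
- loss of water or retro-aldol cleavage of the β-hydroxy ketone 9 during the acid stage;
- in the bromination stage, proton loss from the bromo-oxocarbenium ion (open 2-bromo vinylogous ester) instead of capture by the C10 hydroxyl;
- acid-induced re-opening of 10.

Fallback, from 9 (isolated after the acid stage) back to 12: oxygen transfer instead of bromonium. Dimethyldioxirane in acetone at −40 °C epoxidizes the enol ether, and the C10 hydroxyl opens the epoxide at C7 (Rubottom-type oxidation with internal ketalization) to give (4aS,8S,9aR)-7-hydroxy-8-methoxy-1,1-dimethyldecahydro-4a,8-epoxybenzo[7]annulen-6-one F3. Acetic anhydride and 4-(dimethylamino)pyridine give (4aS,8S,9aR)-8-methoxy-1,1-dimethyl-6-oxodecahydro-4a,8-epoxybenzo[7]annulen-7-yl acetate F4. Reductive cleavage of the α-acetoxy ketone with Me2CuLi and O-sulfonylation as in step 7 give 12.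

**Step 7.** Most likely failures:
- β-elimination of the bridging oxygen from the metal enolate, followed by retro-aldol fragmentation, before O-sulfonylation;
- methyl transfer from the cuprate.

Fallback, from 10 back to 13, with no free enolate: Perkow reaction of the α-bromo ketone with triethyl phosphite (neat, 100 °C) gives diethyl (4aS,8S,9aR)-8-methoxy-1,1-dimethyl-1,2,3,4,5,8,9,9a-octahydro-4a,8-epoxybenzo[7]annulen-6-yl phosphate F5, with the double bond fixed as in 12. Palladium-catalysed coupling of F5 with hexamethyldistannane (Pd(PPh3)4, LiCl, dioxane, 100 °C) gives 13.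

**Step 12.** Most likely failures:
- addition of the free tertiary hydroxyl to the ketene (lactonization to a butenolide);
- slow 6π closure at the hindered C8, with decomposition of the ketene.

Fallback, from 18 back to 21: silylation (TMSCl, imidazole, DMF) gives 3-methoxy-2-(propan-2-yl)-4-(trimethylsilyloxy)-4-[(4aS,8S,9aR)-8-methoxy-1,1-dimethyl-1,2,3,4,5,8,9,9a-octahydro-4a,8-epoxybenzo[7]annulen-6-yl]cyclobut-2-en-1-one F6, whose oxygen cannot add to the ketene. Thermolysis in toluene gives (5R,7S,10S)-7,10-epoxy-7,12-dimethoxy-11-(trimethylsilyloxy)icetexa-8,11,13-trien-14-ol F7. The acid of step 13 removes the silyl group together with the ketal methyl group to give 21, which is oxidized to 22 as before.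

## Further compounds

F1 | step 4 | (4aR,8R)-8-methoxy-1,1-dimethyl-5-(1-phenylethoxy)-1,2,3,4,7,8-hexahydro-4a,8-epoxybenzo[7]annulen-6(5H)-one (configuration of the auxiliary not encoded in the SMILES) | O=C1C[C@]2(OC)C=C3C(C)(C)CCC[C@@]3(C1OC(C)c4ccccc4)O2
F2 | step 4 | (4aS,8R)-8-methoxy-1,1-dimethyl-1,2,3,4,7,8-hexahydro-4a,8-epoxybenzo[7]annulen-6(5H)-one | O=C1C[C@]2(OC)C=C3C(C)(C)CCC[C@@]3(C1)O2
F3 | step 6 | (4aS,8S,9aR)-7-hydroxy-8-methoxy-1,1-dimethyldecahydro-4a,8-epoxybenzo[7]annulen-6-one | O=C1C(O)[C@]2(OC)C[C@@H]3C(C)(C)CCC[C@@]3(C1)O2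
F4 | step 6 | (4aS,8S,9aR)-8-methoxy-1,1-dimethyl-6-oxodecahydro-4a,8-epoxybenzo[7]annulen-7-yl acetate | O=C1C(OC(C)=O)[C@]2(OC)C[C@@H]3C(C)(C)CCC[C@@]3(C1)O2
F5 | step 7 | diethyl (4aS,8S,9aR)-8-methoxy-1,1-dimethyl-1,2,3,4,5,8,9,9a-octahydro-4a,8-epoxybenzo[7]annulen-6-yl phosphate | CCOP(=O)(OCC)OC1=C[C@]2(OC)C[C@@H]3C(C)(C)CCC[C@@]3(C1)O2
F6 | step 12 | 3-methoxy-2-(propan-2-yl)-4-(trimethylsilyloxy)-4-[(4aS,8S,9aR)-8-methoxy-1,1-dimethyl-1,2,3,4,5,8,9,9a-octahydro-4a,8-epoxybenzo[7]annulen-6-yl]cyclobut-2-en-1-one | COC1=C(C(C)C)C(=O)C1(O[Si](C)(C)C)C4=C[C@]2(OC)C[C@@H]3C(C)(C)CCC[C@@]3(C4)O2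
F7 | step 12 | (5R,7S,10S)-7,10-epoxy-7,12-dimethoxy-11-(trimethylsilyloxy)icetexa-8,11,13-trien-14-ol | COc1c(C(C)C)c(O)c2c(c1O[Si](C)(C)C)C[C@@]34CCCC(C)(C)[C@H]3C[C@]2(OC)O4
A1 | alternative 1 | (3aR,7aS)-7a-[(2-bromo-3,5,6-trimethoxy-4-isopropylphenyl)methyl]-4,4-dimethylhexahydro-1-benzofuran-2(3H)-one | O=C1C[C@@H]2C(C)(C)CCC[C@@]2(Cc3c(Br)c(OC)c(C(C)C)c(OC)c3OC)O1
A2 | alternative 2 | methyl (S)-2,4a-bis(tert-butyldimethylsilyloxy)-5,5-dimethyl-4a,5,6,7,8,9-hexahydro-4H-benzo[7]annulene-1-carboxylate (icetexane C8 ester, C9 and C10 silyl ethers, C5=C6) | COC(=O)C1=C(O[Si](C)(C)C(C)(C)C)C[C@@]2(O[Si](C)(C)C(C)(C)C)CCCC(C)(C)C2=CC1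
A3 | alternative 3 | methyl 2-(2-diazo-7,7-dimethylnon-8-ynoyl)-3,4,6-trimethoxy-5-isopropylbenzoate | COC(=O)c1c(OC)c(C(C)C)c(OC)c(OC)c1C(=O)C(=[N+]=[N-])CCCC(C)(C)C#C
A4 | alternative 3 | (7S,10R)-7,10-epoxy-7,11,12,14-tetramethoxyicetexa-5,8,11,13-tetraen-20-one | COc1c(C(C)C)c(OC)c2c(c1OC)C(=O)[C@@]34CCCC(C)(C)C3=C[C@]2(OC)O4
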